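**Retrosynthetic overview**
1. Target ⇐ its bis-silyl ether; ring C (eleven-membered) is closed last at the C(=CH2)–CH2 bond by intramolecular B-alkyl Suzuki–Miyaura coupling of a ring A enol triflate with the terminal alkene of the side chain.
2. Ring B ⇐ intramolecular ring-opening carbonyl–olefin metathesis of a side-chain ketone with a dimethylcyclobutene fused to ring A (new step); it forms the tetrasubstituted alkene and unmasks the methyl ketone needed in line 1.
3. Side chain ⇐ aldol addition of (R)-5-methyloct-7-en-2-one (from (S)-2-methylpent-4-en-1-ol and acetone dimethylhydrazone) to a neopentyl aldehyde on ring A.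
4. Quaternary carbon and acetoxy carbinol of ring A ⇐ key step: stereospecific semipinacol 1,2-vinyl shift of a 2,3-epoxy alcohol made from an enol triflate and acrolein.
5. Ring A with its cis ring-fusion centres ⇐ [2+2] photocycloaddition of (S)-4-silyloxycyclopent-2-enone with but-2-yne; ring order A (with masked four-membered ring) → B → C.

Assumption: (4S)-4-silyloxycyclopent-2-enone, (2S)-2-methylpent-4-en-1-ol and acetone N,N-dimethylhydrazone are taken as purchasable in the stated form and enantiopurity.

**Route**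

Step 1
Reactants: 1 (4S)-4-[(tert-butyldimethylsilyl)oxy]cyclopent-2-en-1-one; 2 but-2-yne
Product: 3 (1S,4S,5R)-4-[(tert-butyldimethylsilyl)oxy]-6,7-dimethylbicyclo[3.2.0]hept-6-en-2-one
Conditions: hν (350 nm, uranium filter), 2 (10 equiv), CH2Cl2, −40 °C; chromatography
Reagents that add atoms: none
Why: Enone–alkyne [2+2] photocycloaddition through the triplet 1,4-biradical adds the alkyne to the face anti to the bulky silyloxy group, which sets both ring-fusion stereocenters (cis by ring constraint), and the minor syn adduct is removed by chromatography.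

Step 2
Reactants: 3 (1S,4S,5R)-4-[(tert-butyldimethylsilyl)oxy]-6,7-dimethylbicyclo[3.2.0]hept-6-en-2-one
Product: 4 (1S,5R)-6,7-dimethylbicyclo[3.2.0]hepta-3,6-dien-2-one
Conditions: DBU, CH2Cl2, 0 °C
Reagents that add atoms: none
Why: E1cB elimination of the β-silyloxy group gives the enone, removing the auxiliary stereocenter while the two ring-fusion centres, which cannot epimerise in the cis-fused bicycle, are kept.

Step 3
Reactants: 4 (1S,5R)-6,7-dimethylbicyclo[3.2.0]hepta-3,6-dien-2-one
Product: 6 (1S,5R)-6,7-dimethylbicyclo[3.2.0]hepta-2,6-dien-2-yl trifluoromethanesulfonate, via lithium enolate 5 (not isolated)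
Conditions: LiBH(s-Bu)3, THF, −78 °C; then PhNTf2, −78 → 0 °C
Reagents that add atoms: N-phenylbis(trifluoromethanesulfonimide), O=S(=O)(N(c1ccccc1)S(=O)(=O)C(F)(F)F)C(F)(F)F
Why: Conjugate reduction by the hindered borohydride gives the enolate regiospecifically and O-sulfonylation traps it as the enol triflate (reductive enolate trapping), with no stereocenter formed.

Step 4
Reactants: 6 (1S,5R)-6,7-dimethylbicyclo[3.2.0]hepta-2,6-dien-2-yl trifluoromethanesulfonate; 7 acrolein
Product: 8 1-[(1S,5R)-6,7-dimethylbicyclo[3.2.0]hepta-2,6-dien-2-yl]prop-2-en-1-ol (both carbinol epimers)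
Conditions: 7 (3 equiv), CrCl2 (4 equiv), NiCl2 (2 mol %), DMF, 23 °C
Reagents that add atoms: none
Why: Nozaki–Hiyama–Kishi coupling (oxidative addition of the enol triflate to zerovalent nickel, transmetallation to trivalent chromium, 1,2-addition to the aldehyde) gives the divinyl carbinol, whose carbinol centre forms unselectively but becomes the formyl carbon in step 6.

Step 5
Reactants: 8 1-[(1S,5R)-6,7-dimethylbicyclo[3.2.0]hepta-2,6-dien-2-yl]prop-2-en-1-ol
Product: 9 2,3-epoxide of 8 with the oxygen on the face opposite the cyclobutene (both carbinol epimers)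
Conditions: VO(acac)2 (5 mol %), t-BuOOH, CH2Cl2, 0 °C
Reagents that add atoms: tert-butyl hydroperoxide, CC(C)(C)OO
Why: Hydroxyl-directed VO(acac)2/t-BuOOH epoxidation reacts only at the allylic trisubstituted ring alkene (the cyclobutene is not directed and the vinyl group is slower) and from the convex face anti to the cis-fused cyclobutene, which sets the two epoxide centres.

Step 6
Reactants: 9 epoxy alcohol
Product: 10 (1S,2S,3R,5R)-2-ethenyl-3-hydroxy-6,7-dimethylbicyclo[3.2.0]hept-6-ene-2-carbaldehyde
Conditions: ZnBr2 (30 mol %), CH2Cl2, 0 → 23 °C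
Reagents that add atoms: none
Why: Type-3 semipinacol rearrangement of the 2,3-epoxy alcohol, in which Lewis-acid opening of the tertiary C–O bond is concerted with anti 1,2-shift of the vinyl group (better migrating group than hydride), creates the quaternary centre with inversion so that vinyl lies on the cyclobutene face and formyl and the new secondary hydroxyl are cis on the opposite face.

Step 7
Reactants: 10 (1S,2S,3R,5R)-2-ethenyl-3-hydroxy-6,7-dimethylbicyclo[3.2.0]hept-6-ene-2-carbaldehyde
Product: 11 (1S,2R,3R,5R)-2-ethenyl-2-(hydroxymethyl)-6,7-dimethylbicyclo[3.2.0]hept-6-en-3-ol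
Conditions: NaBH4, MeOH, 0 °C
Reagents that add atoms: none
Why: Borohydride reduction of the non-enolisable aldehyde to the primary alcohol forms no stereocenter and removes the retro-aldol risk.

Step 8
Reactants: 11 (1S,2R,3R,5R)-2-ethenyl-2-(hydroxymethyl)-6,7-dimethylbicyclo[3.2.0]hept-6-en-3-ol
Product: 13 (1S,2R,3R,5R)-2-{[(tert-butyldimethylsilyl)oxy]methyl}-2-ethenyl-6,7-dimethylbicyclo[3.2.0]hept-6-en-3-yl acetate, via primary silyl ether 12 (not isolated)
Conditions: TBSCl, imidazole, CH2Cl2, 0 °C; then Ac2O, DMAP, pyridine, 23 °C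
Reagents that add atoms: tert-butyldimethylsilyl chloride, CC(C)(C)[Si](C)(C)Cl; acetic anhydride, CC(=O)OC(C)=O
Why: Silylation is selective for the primary hydroxyl and the DMAP-catalysed acylation then esterifies the remaining secondary hydroxyl, so the acetate is installed only after the neighbouring primary oxygen is capped and 1,3-acyl migration is excluded.

Step 9
Reactants: 13 silyl ether acetate
Product: 15 (1S,2S,3R,5R)-2-{[(tert-butyldimethylsilyl)oxy]methyl}-2-formyl-6,7-dimethylbicyclo[3.2.0]hept-6-en-3-yl acetate, via vicinal diol 14 (not isolated)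
Conditions: OsO4 (2 mol %), NaIO4 (4 equiv), 2,6-lutidine, dioxane/H2O 3:1, 23 °C
Reagents that add atoms: sodium periodate (oxygen relayed through OsO4), [Na+].[O-]I(=O)(=O)=O
Why: Lemieux–Johnson oxidation, in which OsO4 dihydroxylates the monosubstituted vinyl group much faster than the hindered tetrasubstituted cyclobutene and NaIO4 cleaves the diol, gives the non-enolisable aldehyde without touching the quaternary centre.

Step 10
Reactants: 16 (2S)-2-methylpent-4-en-1-ol
Product: 17 (4S)-5-iodo-4-methylpent-1-ene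
Conditions: I2, PPh3, imidazole, CH2Cl2, 0 → 23 °C
Reagents that add atoms: iodine, II
Why: Appel-type iodination proceeds by SN2 at the primary carbon and leaves the adjacent stereocenter untouched.

Step 11
Reactants: 18 acetone N,N-dimethylhydrazone; 17 (4S)-5-iodo-4-methylpent-1-ene
Product: 21 (5R)-5-methyloct-7-en-2-one, via lithiated hydrazone 19 (not isolated), via alkylated hydrazone 20 (not isolated)
Conditions: LiN(i-Pr)2, THF, −78 → 0 °C; 17, −78 → 23 °C; then aq. oxalic acid, Et2O, 23 °C
Reagents that add atoms: water, O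
Why: The lithiated hydrazone (azaenolate) is mono-alkylated by the primary iodide (SN2) and hydrolysed to the methyl ketone, the stereocenter being carried over unchanged from 16.

Step 12
Reactants: 21 (5R)-5-methyloct-7-en-2-one; 15 aldehyde
Product: 23 (1S,2R,3R,5R)-2-{[(tert-butyldimethylsilyl)oxy]methyl}-2-[(1S,5R)-1-hydroxy-5-methyl-3-oxooct-7-en-1-yl]-6,7-dimethylbicyclo[3.2.0]hept-6-en-3-yl acetate, via lithium enolate 22 (not isolated)
Conditions: LiN(i-Pr)2, THF, −78 °C; then 15, −78 °C
Reagents that add atoms: none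
Why: Aldol addition of the kinetic (methyl-side) lithium enolate to the aldehyde under Felkin–Anh control, anti to the ring-fusion carbon that carries the cyclobutene and past the small CH2OTBS group, is expected to give the (S)-carbinol needed for ring B, the minor epimer being removed by chromatography.

Step 13
Reactants: 23 aldol adduct
Product: 24 tert-butyldimethylsilyl ether of 23 at the side-chain carbinol
Conditions: TBSOTf, 2,6-lutidine, CH2Cl2, −78 °C
Reagents that add atoms: tert-butyldimethylsilyl trifluoromethanesulfonate, CC(C)(C)[Si](C)(C)OS(=O)(=O)C(F)(F)F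
Why: Silyl triflate silylation of the hindered secondary alcohol blocks retro-aldol cleavage and leaves the carbinol configuration unchanged.

Step 14
Reactants: 24 cyclobutene keto silyl ether
Product: 25 ring A/ring B methyl ketone: cis-fused hexahydroindene with acetyl and acetoxy on ring A, angular CH2OTBS, OTBS on ring B, and methyl plus (3R)-3-methylhex-5-enyl on the new tetrasubstituted alkene
Conditions: FeCl3 (10 mol %), 4 Å MS, ClCH2CH2Cl, 0 → 23 °C
Reagents that add atoms: none
Why: Proposed new method: a Lewis-acid-catalysed intramolecular ring-opening carbonyl–olefin metathesis, in which FeCl3 activates the ketone, the electron-rich tetrasubstituted cyclobutene attacks it through the carbon nearer the tether (six-membered closure, tertiary cation character on the other cyclobutene carbon), and the resulting oxetane cycloreverts to the ring B alkene plus the ring A methyl ketone, driven by release of about 26 kcal/mol of four-ring strain, the closest known reaction types being FeCl3-catalysed ring-closing carbonyl–olefin metathesis of ketones with prenyl-type olefins and hydrazine-catalysed ring-opening carbonyl–olefin metathesis of cyclobutenes with aldehydes; no stereocenter is formed.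

Step 15
Reactants: 25 ring A/ring B methyl ketone
Product: 27 enol triflate of 25 (1-substituted ethenyl trifluoromethanesulfonate on ring A), via potassium enolate 26 (not isolated)
Conditions: KN(SiMe3)2, THF, −78 °C; then PhNTf2, −78 °C
Reagents that add atoms: N-phenylbis(trifluoromethanesulfonimide), O=S(=O)(N(c1ccccc1)S(=O)(=O)C(F)(F)F)C(F)(F)F
Why: Kinetic deprotonation at the methyl group and O-sulfonylation give the 1,1-disubstituted enol triflate without enolising toward, and so without epimerising, the adjacent ring stereocenter.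

Step 16
Reactants: 27 enol triflate
Product: 29 bis(tert-butyldimethylsilyl) ether of 30, via alkylborane 28 (not isolated)
Conditions: 9-BBN, THF, 23 °C; then slow addition to Pd(dppf)Cl2 (20 mol %), AsPh3, Cs2CO3, DMF/THF/H2O, 50 °C, 2 mM
Reagents that add atoms: none
Why: Chemoselective hydroboration of the terminal alkene followed by intramolecular B-alkyl Suzuki–Miyaura coupling under high dilution closes ring C between two termini already held cis on the bicyclic core and delivers the exocyclic methylene directly.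

Step 17
Reactants: 29 bis-silyl ether
Product: 30 CNP0228496.1
Conditions: HF·pyridine, pyridine/THF, 0 → 23 °C
Reagents that add atoms: none
Why: Fluoride desilylation under mildly acidic conditions frees the primary and the ring B hydroxyl without hydrolysis or migration of the secondary acetate.

**Compound list**
1 | (4S)-4-[(tert-butyldimethylsilyl)oxy]cyclopent-2-en-1-one | O=C1C=C[C@@H](O[Si](C)(C)C(C)(C)C)C1 | starting material
2 | but-2-yne | CC#CC | starting material
3 | (1S,4S,5R)-4-[(tert-butyldimethylsilyl)oxy]-6,7-dimethylbicyclo[3.2.0]hept-6-en-2-one | CC1=C(C)[C@@H]2[C@H]1[C@@H](O[Si](C)(C)C(C)(C)C)CC2=O | intermediate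
4 | (1S,5R)-6,7-dimethylbicyclo[3.2.0]hepta-3,6-dien-2-one | CC1=C(C)[C@@H]2[C@H]1C=CC2=O | intermediate
5 | lithium (1S,5R)-6,7-dimethylbicyclo[3.2.0]hepta-2,6-dien-2-olate | CC1=C(C)[C@@H]2[C@H]1CC=C2[O-].[Li+] | intermediate
6 | (1S,5R)-6,7-dimethylbicyclo[3.2.0]hepta-2,6-dien-2-yl trifluoromethanesulfonate | CC1=C(C)[C@@H]2[C@H]1CC=C2OS(=O)(=O)C(F)(F)F | intermediate
7 | acrolein | C=CC=O | starting material
8 | 1-[(1S,5R)-6,7-dimethylbicyclo[3.2.0]hepta-2,6-dien-2-yl]prop-2-en-1-ol, both carbinol epimers | CC1=C(C)[C@@H]2[C@H]1CC=C2C(O)C=C | intermediate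
9 | 2,3-epoxide of 8, oxygen anti to the cyclobutene, both carbinol epimers | CC1=C(C)[C@@H]2[C@H]1C[C@H]3O[C@@]23C(O)C=C | intermediate
10 | (1S,2S,3R,5R)-2-ethenyl-3-hydroxy-6,7-dimethylbicyclo[3.2.0]hept-6-ene-2-carbaldehyde | CC1=C(C)[C@@H]2[C@H]1C[C@@H](O)[C@]2(C=O)C=C | intermediate
11 | (1S,2R,3R,5R)-2-ethenyl-2-(hydroxymethyl)-6,7-dimethylbicyclo[3.2.0]hept-6-en-3-ol | CC1=C(C)[C@@H]2[C@H]1C[C@@H](O)[C@]2(CO)C=C | intermediate
12 | (1S,2R,3R,5R)-2-{[(tert-butyldimethylsilyl)oxy]methyl}-2-ethenyl-6,7-dimethylbicyclo[3.2.0]hept-6-en-3-ol | CC1=C(C)[C@@H]2[C@H]1C[C@@H](O)[C@]2(CO[Si](C)(C)C(C)(C)C)C=C | intermediate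
13 | (1S,2R,3R,5R)-2-{[(tert-butyldimethylsilyl)oxy]methyl}-2-ethenyl-6,7-dimethylbicyclo[3.2.0]hept-6-en-3-yl acetate | CC1=C(C)[C@@H]2[C@H]1C[C@@H](OC(C)=O)[C@]2(CO[Si](C)(C)C(C)(C)C)C=C | intermediate
14 | 1,2-diol from the vinyl group of 13, both epimers | CC1=C(C)[C@@H]2[C@H]1C[C@@H](OC(C)=O)[C@]2(CO[Si](C)(C)C(C)(C)C)C(O)CO | intermediate
15 | (1S,2S,3R,5R)-2-{[(tert-butyldimethylsilyl)oxy]methyl}-2-formyl-6,7-dimethylbicyclo[3.2.0]hept-6-en-3-yl acetate | CC1=C(C)[C@@H]2[C@H]1C[C@@H](OC(C)=O)[C@]2(CO[Si](C)(C)C(C)(C)C)C=O | intermediate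
16 | (2S)-2-methylpent-4-en-1-ol | C=CC[C@H](C)CO | starting material
17 | (4S)-5-iodo-4-methylpent-1-ene | C=CC[C@H](C)CI | intermediate
18 | acetone N,N-dimethylhydrazone | CC(C)=NN(C)C | starting material
19 | lithiated acetone N,N-dimethylhydrazone (azaenolate) | C=C(C)[N-]N(C)C.[Li+] | intermediate
20 | (5R)-5-methyloct-7-en-2-one N,N-dimethylhydrazone | C=CC[C@H](C)CCC(C)=NN(C)C | intermediate
21 | (5R)-5-methyloct-7-en-2-one | C=CC[C@H](C)CCC(C)=O | intermediate
22 | lithium (5R)-5-methylocta-1,7-dien-2-olate | C=CC[C@H](C)CCC(=C)[O-].[Li+] | intermediate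
23 | (1S,2R,3R,5R)-2-{[(tert-butyldimethylsilyl)oxy]methyl}-2-[(1S,5R)-1-hydroxy-5-methyl-3-oxooct-7-en-1-yl]-6,7-dimethylbicyclo[3.2.0]hept-6-en-3-yl acetate | CC1=C(C)[C@@H]2[C@H]1C[C@@H](OC(C)=O)[C@]2(CO[Si](C)(C)C(C)(C)C)[C@@H](O)CC(=O)CC[C@@H](C)CC=C | intermediate
24 | tert-butyldimethylsilyl ether of 23 at the side-chain carbinol | CC1=C(C)[C@@H]2[C@H]1C[C@@H](OC(C)=O)[C@]2(CO[Si](C)(C)C(C)(C)C)[C@@H](O[Si](C)(C)C(C)(C)C)CC(=O)CC[C@@H](C)CC=C | intermediate
25 | ring A/ring B methyl ketone (cis-fused hexahydroindene; acetyl cis to ring B on ring A, acetoxy, angular CH2OTBS, ring B OTBS, alkene methyl and (3R)-3-methylhex-5-enyl; ring stereocentres as in 30) | C=CC[C@H](C)CCC2=C(C)[C@@H]3[C@H](C(C)=O)C[C@@H](OC(C)=O)[C@]3(CO[Si](C)(C)C(C)(C)C)[C@@H](O[Si](C)(C)C(C)(C)C)C2 | intermediate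
26 | potassium enolate of 25 (methyl side) | C=CC[C@H](C)CCC2=C(C)[C@@H]3[C@H](C(=C)[O-])C[C@@H](OC(C)=O)[C@]3(CO[Si](C)(C)C(C)(C)C)[C@@H](O[Si](C)(C)C(C)(C)C)C2.[K+] | intermediate
27 | enol triflate of 25 | C=CC[C@H](C)CCC2=C(C)[C@@H]3[C@H](C(=C)OS(=O)(=O)C(F)(F)F)C[C@@H](OC(C)=O)[C@]3(CO[Si](C)(C)C(C)(C)C)[C@@H](O[Si](C)(C)C(C)(C)C)C2 | intermediate
28 | B-alkyl-9-borabicyclo[3.3.1]nonane from hydroboration of 27 | B4(C5CCCC4CCC5)CCC[C@H](C)CCC2=C(C)[C@@H]3[C@H](C(=C)OS(=O)(=O)C(F)(F)F)C[C@@H](OC(C)=O)[C@]3(CO[Si](C)(C)C(C)(C)C)[C@@H](O[Si](C)(C)C(C)(C)C)C2 | intermediate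
29 | bis(tert-butyldimethylsilyl) ether of 30 (primary and ring B secondary oxygen silylated) | C=C1CCC[C@H](C)CCC2=C(C)[C@@H]3[C@H]1C[C@@H](OC(C)=O)[C@]3(CO[Si](C)(C)C(C)(C)C)[C@@H](O[Si](C)(C)C(C)(C)C)C2 | intermediate
30 | CNP0228496.1 (tricyclic ring A/B/C acetate diol) | C=C1CCC[C@H](C)CCC2=C(C)[C@@H]3[C@H]1C[C@@H](OC(C)=O)[C@]3(CO)[C@@H](O)C2 | target

**Step count and risks**
Total steps: 17. Longest linear sequence: 15 (steps 1–9 and 12–17).

Most likely to fail, in order:

Step 14 (the new ring-opening carbonyl–olefin metathesis). A carbonyl-ene reaction of the cyclobutene methyl groups, cationic rearrangement of the four-membered ring, loss of the β-silyloxy group or epimerisation next to the new acetyl group may compete. The fallback uses known chemistry, sets out from 24 and comes back at 25. Ozonolysis with one equivalent of O3 (pyridine, CH2Cl2, −78 °C, then Me2S) cleaves the strained tetrasubstituted cyclobutene ahead of the terminal alkene and gives the triketone F1. Intramolecular McMurry coupling of its 1,6-diketone pair (TiCl3(DME)1.5, Zn–Cu couple, DME, reflux, slow addition) then closes ring B to 25; six-membered ring preference and high dilution are relied on to spare the third ketone.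

Step 16 (closure of the eleven-membered ring C). Protodeboronation, β-hydride elimination or dimerisation may win over the strained ring closure. The fallback sets out from 27 and comes back at 29. Hydroboration–oxidation (9-BBN, then NaBO3) gives the primary alcohol F2, and Dess–Martin oxidation gives the aldehyde F3. Nozaki–Hiyama–Kishi macrocyclisation (CrCl2, NiCl2 catalyst, DMF/THF, high dilution) gives the macrocyclic allylic alcohol F4. Methyl chloroformate/pyridine gives the allylic methyl carbonate F5, and Pd(OAc)2/PBu3/HCO2NH4 reduction, which delivers hydride to the more substituted allyl terminus, gives 29 with the exocyclic methylene.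

Step 9 (vinyl cleavage beside the cyclobutene). Osmylation of the strained cyclobutene or slow reaction of the hindered vinyl group may spoil the selectivity. The fallback sets out from 11 and comes back at 15. VO(acac)2/t-BuOOH epoxidises only the vinyl group, directed by the homoallylic hydroxyls, and gives the epoxy diol F6. Silylation and acetylation under the conditions of step 8 give the protected epoxide F7, and periodic acid (H5IO6, THF/Et2O, 0 °C) cleaves the terminal epoxide to 15.

**Further compounds**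
F1 | step 14 | triketone from cyclobutene ozonolysis of 24 (two ring A acetyl groups, side-chain ketone, terminal alkene intact) | CC(=O)[C@@H]1[C@H](C(C)=O)C[C@@H](OC(C)=O)[C@]1(CO[Si](C)(C)C(C)(C)C)[C@@H](O[Si](C)(C)C(C)(C)C)CC(=O)CC[C@@H](C)CC=C
F2 | step 16 | primary alcohol from hydroboration–oxidation of 27 | OCCC[C@H](C)CCC2=C(C)[C@@H]3[C@H](C(=C)OS(=O)(=O)C(F)(F)F)C[C@@H](OC(C)=O)[C@]3(CO[Si](C)(C)C(C)(C)C)[C@@H](O[Si](C)(C)C(C)(C)C)C2
F3 | step 16 | aldehyde from F2 | O=CCC[C@H](C)CCC2=C(C)[C@@H]3[C@H](C(=C)OS(=O)(=O)C(F)(F)F)C[C@@H](OC(C)=O)[C@]3(CO[Si](C)(C)C(C)(C)C)[C@@H](O[Si](C)(C)C(C)(C)C)C2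
F4 | step 16 | macrocyclic allylic alcohol (hydroxyl on the ring C carbon next to the exocyclic alkene, both epimers) | C=C1C(O)CC[C@H](C)CCC2=C(C)[C@@H]3[C@H]1C[C@@H](OC(C)=O)[C@]3(CO[Si](C)(C)C(C)(C)C)[C@@H](O[Si](C)(C)C(C)(C)C)C2
F5 | step 16 | allylic methyl carbonate of F4 | C=C1C(OC(=O)OC)CC[C@H](C)CCC2=C(C)[C@@H]3[C@H]1C[C@@H](OC(C)=O)[C@]3(CO[Si](C)(C)C(C)(C)C)[C@@H](O[Si](C)(C)C(C)(C)C)C2
F6 | step 9 | epoxy diol from vinyl epoxidation of 11 (both epoxide epimers) | CC1=C(C)[C@@H]2[C@H]1C[C@@H](O)[C@]2(CO)C3CO3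
F7 | step 9 | primary silyl ether secondary acetate of F6 | CC1=C(C)[C@@H]2[C@H]1C[C@@H](OC(C)=O)[C@]2(CO[Si](C)(C)C(C)(C)C)C3CO3
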